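**Retrosynthetic overview**
1. Target ⇐ acetylation and desilylation of a macrocyclic allylic alcohol; the 11-membered ring is closed last by an intramolecular Ni/Cr (Nozaki–Hiyama–Kishi) addition of a ring enol triflate to a side-chain aldehyde.
2. The exocyclic diene arm ⇐ Ni/Cr coupling of a 2-propenyl triflate (from a methyl ketone) with a C6 aldehyde cut from (S)-citronellol, then dehydration.
3. The cis-hydrindane carrying that methyl ketone ⇐ ozonolysis/intramolecular aldol ring contraction of a cis-octalin, then face-selective hydrogenation.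
4. The cis-octalin ⇐ key Diels–Alder cycloaddition of isoprene to trans-6-hydroxy-(S)-carvone, which sets the quaternary methyl carbon and the ring fusion; the carvone isopropenyl carbon later becomes the enol triflate carbon.
5. Ring order: cyclohexane (bought in carvone) → Diels–Alder ring → contracted to the cyclopentane → 11-membered ring.

Assumption: (S)-(+)-carvone and (S)-(−)-citronellol are bought enantiopure. β means the face of the angular methyl group, α the opposite face. Octalins use naphthalene locants and hydrindanes use indene locants (C7a = angular carbon, C3 = carbon bearing the acyl arm).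

Step 1
Reactants: 1 (S)-(+)-carvone
Product: 2 trans-6-hydroxycarvone [(5R,6R)-6-hydroxy-2-methyl-5-(prop-1-en-2-yl)cyclohex-2-en-1-one]
Conditions: KN(SiMe3)2, THF, −78 °C; racemic 2-(phenylsulfonyl)-3-phenyloxaziridine, −78 °C; AcOH
Reagents that add atoms: 2-(phenylsulfonyl)-3-phenyloxaziridine, O=S(=O)(c1ccccc1)N1OC1c1ccccc1
Why: Kinetic α′-enolate hydroxylation (Davis oxidation); the oxidant approaches C6 anti to the C5 isopropenyl group, giving the trans ketol.

Step 2
Reactants: 2 trans-6-hydroxycarvone; 3 isoprene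
Product: 4 cis-fused adduct 2α-hydroxy-6,8aβ-dimethyl-3β-(prop-1-en-2-yl)-3,4,4a,5,8,8a-hexahydronaphthalen-1(2H)-one (4a-H β)
Conditions: Me2AlCl (2.2 equiv), isoprene (10 equiv), CH2Cl2, −30 → 0 °C; aq. HCl
Reagents that add atoms: none
Why: Lewis-acid-promoted Diels–Alder cycloaddition of the chelated α′-alkoxy enone; the diene adds suprafacially to the face anti to the isopropenyl group with "para" regiochemistry, so the angular methyl and 4a-H end up cis and β.

Step 3
Reactants: 4 Diels–Alder adduct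
Product: 5 6,8aβ-dimethyl-3β-(prop-1-en-2-yl)-1,2,3,4,4a,5,8,8a-octahydronaphthalene-1β,2α-diol (4a-H β)
Conditions: Me4NBH(OAc)3, MeCN–AcOH (1:1), −20 °C
Reagents that add atoms: none
Why: Hydroxyl-directed reduction (internal hydride delivery from the acetoxyborohydride bound to the 2α-OH) puts the new hydroxyl trans to it, i.e. 1β and cis to the angular methyl.

Step 4
Reactants: 5 trans-diol
Product: 6 1β,2α-bis(tert-butyldimethylsilyl) ether of 5
Conditions: TBSOTf (2.5 equiv), 2,6-lutidine, CH2Cl2, 0 °C → rt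
Reagents that add atoms: tert-butyldimethylsilyl triflate, CC(C)(C)[Si](C)(C)OS(=O)(=O)C(F)(F)F
Why: Silylation of both secondary alcohols with the reactive silyl triflate; no stereocentre is touched.

Step 5
Reactants: 6 bis-silyl ether
Product: 8 3,5β-diacetyl-6α,7β-bis(tert-butyldimethylsilyloxy)-7aβ-methyl-3aβ,4,5,6,7,7a-hexahydro-1H-indene, via keto-aldehyde 7 (not isolated)
Conditions: O3, CH2Cl2–MeOH, −78 °C; Me2S; then KOH (0.2 equiv), MeOH, 0 °C
Reagents that add atoms: ozone, [O-][O+]=O
Why: Ozonolysis cleaves both alkenes, and the methylene of the 2-oxopropyl arm then closes onto the aldehyde in an intramolecular aldol condensation, contracting the Diels–Alder ring to the acetylcyclopentene; ring-fusion centres are untouched and the 5-acetyl stays equatorial (β).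

Step 6
Reactants: 8 diacetyl hexahydroindene
Product: 9 5β-acetoxy-3-acetyl-6α,7β-bis(tert-butyldimethylsilyloxy)-7aβ-methyl-3aβ,4,5,6,7,7a-hexahydro-1H-indene
Conditions: mCPBA, Na2HPO4, CH2Cl2, rt
Reagents that add atoms: 3-chloroperoxybenzoic acid, OOC(=O)c1cccc(Cl)c1
Why: Baeyer–Villiger oxidation of the saturated methyl ketone only (secondary alkyl migrates with retention; the conjugated acetyl is inert).

Step 7
Reactants: 9 enone acetate
Product: 10 5β-acetoxy-3α-acetyl-6α,7β-bis(tert-butyldimethylsilyloxy)-7aβ-methyl-3aβ-octahydro-1H-indene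
Conditions: H2 (1 atm), Pd/C, EtOAc, rt
Reagents that add atoms: none
Why: Heterogeneous syn-hydrogenation from the convex (β) face of the cis-hydrindene, since the concave face is blocked by the folded cyclohexane; this places H-3 β and the acetyl group α, cis to C4.

Step 8
Reactants: 10 methyl ketone
Product: 11 1-[5β-acetoxy-6α,7β-bis(tert-butyldimethylsilyloxy)-7aβ-methyl-3aβ-octahydro-1H-inden-3α-yl]ethenyl trifluoromethanesulfonate
Conditions: KN(SiMe3)2, THF, −78 °C; PhNTf2, −78 → −30 °C
Reagents that add atoms: N-phenylbis(trifluoromethanesulfonimide), O=S(=O)(N(c1ccccc1)S(=O)(=O)C(F)(F)F)C(F)(F)F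
Why: Kinetic deprotonation at the methyl group and O-triflation of the enolate; the low temperature avoids enolisation toward C3, so its configuration is kept.

Step 9
Reactants: 12 (S)-(−)-citronellol
Product: 13 (S)-citronellol triethylsilyl ether
Conditions: TESCl, imidazole, CH2Cl2, 0 °C
Reagents that add atoms: chlorotriethylsilane, CC[Si](Cl)(CC)CC
Why: Silyl protection of the primary alcohol; the methyl-bearing stereocentre is bought.

Step 10
Reactants: 13 silyl ether
Product: 14 (4S)-4-methyl-6-(triethylsilyloxy)hexanal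
Conditions: O3, CH2Cl2, −78 °C; Me2S
Reagents that add atoms: ozone, [O-][O+]=O
Why: Ozonolysis of the trisubstituted alkene gives the C6 aldehyde without touching the stereocentre.

Step 11
Reactants: 11 alkenyl triflate; 14 aldehyde
Product: 15 allylic alcohol: 10 with the 3α-acetyl replaced by a (6S)-3-hydroxy-6-methyl-8-(triethylsilyloxy)oct-1-en-2-yl group (both carbinol epimers)
Conditions: CrCl2 (4 equiv), NiCl2 (2 mol %), DMF, rt
Reagents that add atoms: none
Why: Nozaki–Hiyama–Kishi coupling (nickel inserts into the triflate, the alkenylchromium adds to the aldehyde); the new carbinol centre is removed in the next step.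

Step 12
Reactants: 15 allylic alcohol
Product: 16 diene: 5β-acetoxy-6α,7β-bis(tert-butyldimethylsilyloxy)-7aβ-methyl-3α-[(3E,6S)-6-methyl-8-(triethylsilyloxy)octa-1,3-dien-2-yl]-3aβ-octahydro-1H-indene
Conditions: Ph2S[OC(CF3)2Ph]2 (Martin sulfurane), CH2Cl2, 0 °C → rt
Reagents that add atoms: none
Why: Dehydration through the alkoxysulfurane (anti elimination toward the only β-CH2) gives the conjugated (E)-1,3-diene.

Step 13
Reactants: 16 diene acetate
Product: 17 the corresponding 5β-alcohol
Conditions: iBu2AlH (2.5 equiv), CH2Cl2, −78 °C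
Reagents that add atoms: none
Why: Reductive cleavage of the only ester; silyl ethers and the diene are inert.

Step 14
Reactants: 17 alcohol
Product: 18 the corresponding 5-ketone
Conditions: Dess–Martin periodinane, NaHCO3, CH2Cl2, rt
Reagents that add atoms: none
Why: Dess–Martin oxidation under buffered conditions; the stereocentre created by the Baeyer–Villiger step is erased as planned.

Step 15
Reactants: 18 ketone
Product: 19 the corresponding 4-methylidene-5-ketone
Conditions: LiN(iPr)2, THF, −78 °C; CH2=NMe2+ I−, −78 °C → rt; MeI; NaHCO3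
Reagents that add atoms: dimethyl(methylidene)ammonium iodide (Eschenmoser's salt), C=[N+](C)C.[I-]
Why: Kinetic enolisation away from the silyloxy-bearing α-carbon, Mannich reaction, quaternisation and elimination give the α-methylene ketone.

Step 16
Reactants: 19 α-methylene ketone
Product: 20 6α,7β-bis(tert-butyldimethylsilyloxy)-4,7aβ-dimethyl-3α-[(3E,6S)-6-methyl-8-(triethylsilyloxy)octa-1,3-dien-2-yl]-2,3,3aβ,6,7,7a-hexahydro-1H-inden-5-yl trifluoromethanesulfonate
Conditions: LiBH(sBu)3, THF, −78 °C; PhNTf2, −78 → 0 °C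
Reagents that add atoms: N-phenylbis(trifluoromethanesulfonimide), O=S(=O)(N(c1ccccc1)S(=O)(=O)C(F)(F)F)C(F)(F)F
Why: Conjugate hydride reduction gives the tetrasubstituted enolate regiospecifically and O-triflation traps it, installing the ring methyl and the tetrasubstituted alkene.

Step 17
Reactants: 20 enol triflate
Product: 21 aldehyde: 20 with the CH2OSiEt3 terminus converted to CHO
Conditions: (COCl)2, DMSO, CH2Cl2, −78 → −40 °C; Et3N, → 0 °C
Reagents that add atoms: none
Why: Swern oxidation that cleaves the primary triethylsilyl ether in situ and oxidises it to the aldehyde; the secondary TBS ethers survive.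

Step 18
Reactants: 21 triflate-aldehyde
Product: 22 macrocyclic allylic alcohol (the target without its acetyl group and with both ring hydroxyls as TBS ethers)
Conditions: CrCl2 (10 equiv), NiCl2 (5 mol %), DMSO–DMF, 0.002 M, rt
Reagents that add atoms: none
Why: Intramolecular Nozaki–Hiyama–Kishi reaction closes the 11-membered ring; the (S)-carbinol is expected from addition to the aldehyde face that points away from the neighbouring silyloxy group, but this is substrate control and not secured.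

Step 19
Reactants: 22 macrocyclic alcohol
Product: 23 acetate of 22
Conditions: Ac2O, pyridine, DMAP (cat.), CH2Cl2, rt
Reagents that add atoms: acetic anhydride, CC(=O)OC(C)=O
Why: Acylation of the only free hydroxyl with retention.

Step 20
Reactants: 23 bis-silyl ether acetate
Product: 24 target (CNP0291538.1)
Conditions: HF·pyridine, pyridine–THF, 0 °C → rt
Reagents that add atoms: none
Why: Buffered fluoride desilylation frees both ring hydroxyls and leaves the allylic acetate and diene intact.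

**Compound list**
1 | (S)-(+)-carvone | O=C1C(C)=CC[C@H](C(C)=C)C1 | starting material
2 | trans-6-hydroxycarvone (5R,6R) | O=C1C(C)=CC[C@H](C(C)=C)[C@H]1O | intermediate
3 | isoprene | C=CC(C)=C | starting material
4 | cis-octalone Diels–Alder adduct | CC1=CC[C@]2(C)C(=O)[C@H](O)[C@@H](C(C)=C)C[C@@H]2C1 | intermediate
5 | octalin 1β,2α-diol | CC1=CC[C@]2(C)[C@@H](O)[C@H](O)[C@@H](C(C)=C)C[C@@H]2C1 | intermediate
6 | bis-TBS ether of 5 | CC1=CC[C@]2(C)[C@@H](O[Si](C)(C)C(C)(C)C)[C@H](O[Si](C)(C)C(C)(C)C)[C@@H](C(C)=C)C[C@@H]2C1 | intermediate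
7 | keto-aldehyde: 4β-acetyl-2β,3α-bis(TBSO)-1β-methyl-1α-(2-oxoethyl)-6α-(2-oxopropyl)cyclohexane | O=CC[C@]1(C)[C@@H](O[Si](C)(C)C(C)(C)C)[C@H](O[Si](C)(C)C(C)(C)C)[C@@H](C(C)=O)C[C@@H]1CC(C)=O | intermediate
8 | 3,5β-diacetyl hexahydroindene | CC(=O)C1=CC[C@]2(C)[C@@H](O[Si](C)(C)C(C)(C)C)[C@H](O[Si](C)(C)C(C)(C)C)[C@@H](C(C)=O)C[C@H]12 | intermediate
9 | 5β-acetoxy-3-acetyl hexahydroindene | CC(=O)C1=CC[C@]2(C)[C@@H](O[Si](C)(C)C(C)(C)C)[C@H](O[Si](C)(C)C(C)(C)C)[C@@H](OC(C)=O)C[C@H]12 | intermediate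
10 | 5β-acetoxy-3α-acetyl octahydroindene | CC(=O)[C@@H]1CC[C@]2(C)[C@@H](O[Si](C)(C)C(C)(C)C)[C@H](O[Si](C)(C)C(C)(C)C)[C@@H](OC(C)=O)C[C@H]12 | intermediate
11 | 2-propenyl triflate | C=C(OS(=O)(=O)C(F)(F)F)[C@@H]1CC[C@]2(C)[C@@H](O[Si](C)(C)C(C)(C)C)[C@H](O[Si](C)(C)C(C)(C)C)[C@@H](OC(C)=O)C[C@H]12 | intermediate
12 | (S)-(−)-citronellol | CC(C)=CCC[C@H](C)CCO | starting material
13 | (S)-citronellol TES ether | CC(C)=CCC[C@H](C)CCO[Si](CC)(CC)CC | intermediate
14 | (4S)-4-methyl-6-(triethylsilyloxy)hexanal | O=CCC[C@H](C)CCO[Si](CC)(CC)CC | intermediate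
15 | allylic alcohol (epimers at the carbinol) | C=C(C(O)CC[C@H](C)CCO[Si](CC)(CC)CC)[C@@H]1CC[C@]2(C)[C@@H](O[Si](C)(C)C(C)(C)C)[C@H](O[Si](C)(C)C(C)(C)C)[C@@H](OC(C)=O)C[C@H]12 | intermediate
16 | (E)-diene acetate | C=C(/C=C/C[C@H](C)CCO[Si](CC)(CC)CC)[C@@H]1CC[C@]2(C)[C@@H](O[Si](C)(C)C(C)(C)C)[C@H](O[Si](C)(C)C(C)(C)C)[C@@H](OC(C)=O)C[C@H]12 | intermediate
17 | diene 5β-alcohol | C=C(/C=C/C[C@H](C)CCO[Si](CC)(CC)CC)[C@@H]1CC[C@]2(C)[C@@H](O[Si](C)(C)C(C)(C)C)[C@H](O[Si](C)(C)C(C)(C)C)[C@@H](O)C[C@H]12 | intermediate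
18 | diene 5-ketone | C=C(/C=C/C[C@H](C)CCO[Si](CC)(CC)CC)[C@@H]1CC[C@]2(C)[C@@H](O[Si](C)(C)C(C)(C)C)[C@H](O[Si](C)(C)C(C)(C)C)C(=O)C[C@H]12 | intermediate
19 | 4-methylidene-5-ketone | C=C(/C=C/C[C@H](C)CCO[Si](CC)(CC)CC)[C@@H]1CC[C@]2(C)[C@@H](O[Si](C)(C)C(C)(C)C)[C@H](O[Si](C)(C)C(C)(C)C)C(=O)C(=C)[C@H]12 | intermediate
20 | ring enol triflate | C=C(/C=C/C[C@H](C)CCO[Si](CC)(CC)CC)[C@@H]1CC[C@]2(C)[C@@H](O[Si](C)(C)C(C)(C)C)[C@H](O[Si](C)(C)C(C)(C)C)C(OS(=O)(=O)C(F)(F)F)=C(C)[C@H]12 | intermediate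
21 | triflate-aldehyde | C=C(/C=C/C[C@H](C)CC=O)[C@@H]1CC[C@]2(C)[C@@H](O[Si](C)(C)C(C)(C)C)[C@H](O[Si](C)(C)C(C)(C)C)C(OS(=O)(=O)C(F)(F)F)=C(C)[C@H]12 | intermediate
22 | macrocyclic allylic alcohol, bis-TBS | C=C1/C=C/C[C@H](C)C[C@H](O)C2=C(C)[C@@H]3[C@H]1CC[C@]3(C)[C@@H](O[Si](C)(C)C(C)(C)C)[C@@H]2O[Si](C)(C)C(C)(C)C | intermediate
23 | macrocyclic acetate, bis-TBS | C=C1/C=C/C[C@H](C)C[C@H](OC(C)=O)C2=C(C)[C@@H]3[C@H]1CC[C@]3(C)[C@@H](O[Si](C)(C)C(C)(C)C)[C@@H]2O[Si](C)(C)C(C)(C)C | intermediate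
24 | CNP0291538.1 | C=C1/C=C/C[C@H](C)C[C@H](OC(C)=O)C2=C(C)[C@@H]3[C@H]1CC[C@]3(C)[C@@H](O)[C@@H]2O | target

**Totals**
Total steps: 20. Longest linear sequence: 18 (carvone 1 → 24; steps 1–8 and 11–20).

**Three steps most likely to fail**

Step 7 (hydrogenation, sets the configuration at C3). The 7β-silyloxy group sits on the convex surface and may erode or reverse the facial preference. Fallback, setting out from 9: both silyl ethers are removed with HF·pyridine to give the diol enone F1. Hydrogenation with [Ir(cod)(PCy3)(py)]PF6 in CH2Cl2 is then directed by the 7β-hydroxyl, which delivers H2 to the β face and gives the 3α-acetyl diol F2. TBSOTf/2,6-lutidine re-silylates both hydroxyls and the route is rejoined at 10.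

Step 12 (dehydration to the (E)-diene). The allylic alkoxysulfurane may ionise, giving ethers or E/Z mixtures. Fallback, setting out from 15: methyl chloroformate/pyridine gives the allylic methyl carbonate F3. Pd(PPh3)4 (5 mol %) in hot dioxane ionises it to the π-allyl palladium complex, and β-hydride elimination toward the chain gives the (E)-1,3-diene, rejoining at 16.

Step 18 (macrocyclisation and carbinol configuration). Ring closure with a tetrasubstituted alkenyl triflate may be low-yielding, and the carbinol configuration is not secured. Fallback, setting out from 22 as obtained (wrong epimer or mixture): Dess–Martin oxidation gives the macrocyclic enone F4. Reduction with NaBH4/CeCl3·7H2O in MeOH at −78 °C attacks the carbonyl from the outer face of the rigid ring and returns to 22.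

**Further compounds**
F1 | step 7 | 5β-acetoxy-3-acetyl-7aβ-methyl-3aβ,4,5,6,7,7a-hexahydro-1H-indene-6α,7β-diol | CC(=O)C1=CC[C@]2(C)[C@@H](O)[C@H](O)[C@@H](OC(C)=O)C[C@H]12
F2 | step 7 | 5β-acetoxy-3α-acetyl-7aβ-methyl-3aβ-octahydro-1H-indene-6α,7β-diol | CC(=O)[C@@H]1CC[C@]2(C)[C@@H](O)[C@H](O)[C@@H](OC(C)=O)C[C@H]12
F3 | step 12 | methyl carbonate of allylic alcohol 15 | C=C(C(OC(=O)OC)CC[C@H](C)CCO[Si](CC)(CC)CC)[C@@H]1CC[C@]2(C)[C@@H](O[Si](C)(C)C(C)(C)C)[C@H](O[Si](C)(C)C(C)(C)C)[C@@H](OC(C)=O)C[C@H]12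
F4 | step 18 | macrocyclic enone (carbinol of 22 oxidised to ketone) | C=C1/C=C/C[C@H](C)CC(=O)C2=C(C)[C@@H]3[C@H]1CC[C@]3(C)[C@@H](O[Si](C)(C)C(C)(C)C)[C@@H]2O[Si](C)(C)C(C)(C)C
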